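In a one-step world the substrate consumed would stand entirely as target, but the autumn run at 8.00 h shows 60.1 % target for 91.0 % of substrate gone, so an uncatalysed path runs beside the catalysed one.

| flask | substrate | gas phase | catalyst | remark | time |
|---|---|---|---|---|---|
| spring | 32 mM | 2.8 mM (held) | 0.5 mol% | run made earlier |  |
| summer | 32 mM | 2.8 mM (held) | 0.75 mol% | run made earlier |  |
| autumn | 64 mM | 2.8 mM (held) | 1 mol% | run made earlier |  |
| flask | 32 mM | 2.8 mM (held) | 1 mol% |  | 10 h |

- spring (time / h: target / %, substrate / %): 2.00: 8.3, 73.6; 4.00: 14.6, 58.4; 6.00: 19.2, 45.1; 8.00: 23.6, 31.9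
- summer (time / h: target / %, substrate / %): 2.00: 10.9, 73.6; 4.00: 22.0, 52.2; 6.00: 26.7, 39.5; 8.00: 30.8, 27.1
- autumn (time / h: target / %, substrate / %): 1.00: 13.6, 80.6; 3.00: 33.6, 49.0; 5.00: 48.7, 28.1; 8.00: 60.1, 9.0

(readings scatter by 1 percentage point)

- target at 10 h, in percent of the substrate charged
- the change that raises the amount of target at 10 h, in percent of the substrate charged most ("none" if none brings more than 2 percentage points) (eta / alpha / theta / none)
- amount of target at 10 h, in percent of the substrate charged, after alpha

- eta: doubling the transfer coefficient of the gas phase, all else as stated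
- alpha: doubling the saturation concentration of gas phase, all else as stated
- theta: doubling the amount of catalyst, all else as stated

- at the start none of the gas is dissolved
- what may be going on: substrate + dissolved gas -> uncatalysed product; substrate + dissolved gas + catalyst -> catalyst + target; gas phase <-> dissolved gas; dissolved gas -> decomposed reagent

I count catalytic turnovers against background events. Taking uncatalysed product as substrate lost minus target, the last readings give target per uncatalysed product, divided by c_catalyst, as 3.31 mM⁻¹ in spring, 3.05 mM⁻¹ in summer and 3.04 mM⁻¹ in autumn. Their mean is 3.13 mM⁻¹, the partition gain, a selectivity factor per unit of c_catalyst. Both steps take dissolved gas, so c_dissolved gas cancels from this ratio.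

The flask therefore has a ratio of 1.00, and target runs towards a level of 50.1 %. The spring readings, treated as pseudo-first-order, leave a background constant of 0.0951 h⁻¹, so the flask's substrate decays at 0.191 h⁻¹. With c_dissolved gas taken as steady, its target curve starts with a slope of 0.0957 h⁻¹ as a fraction of the charge, crosses the falling substrate near 5.76 h, and bends to 42.6 % at 10 h. The autumn readings, with twice the substrate, leave a background constant of 0.100 h⁻¹, close to the spring value, so I expect little from eta. Alpha, which I take to double c_dissolved gas, leaves the level where it is and doubles the decay constant, so target reaches 49.0 %. Doubling the catalyst lifts the level to 66.7 % and gives 62.9 % at 10 h, more than alpha gives, so I choose theta.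

The forecast gives 43.5 %, higher than mine, with theta as the best change and 49.5 % after alpha, holding that “gas supply is not strongly limiting”.

The flask gives 43.0 %, theta with a gain of 20 percentage points, and 49.5 % after alpha.

substrate + dissolved gas → uncatalysed product (k = 0.0100 M⁻¹ s⁻¹); substrate + dissolved gas + catalyst → catalyst + target (k = 32.0 M⁻² s⁻¹); gas phase ⇌ dissolved gas, rate k3*(csat - [dissolved gas]) (kL = 0.00650 s⁻¹); dissolved gas → decomposed reagent (k = 1.90 × 10⁻⁴ s⁻¹) For the flask's target to move 5 points, with all else held, the catalyst would have to stand at 0.83 mol% or 1.2 mol%. At 10.0 h the flask holds 43.0 % target and 42.0 % uncatalysed product, a ratio of 1.02 against my 1.00. A neighbouring flask keeps 1 mol% but charges 19 mM of substrate, so the partition gain gives it a ratio of 0.595. It ends with 29.6 % target and 48.8 % uncatalysed product, a ratio of 0.607.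

Readings and results are simulated on assumed constants.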